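**Retrosynthetic overview**

- Numbering: C1 = ring-fusion carbon bearing CH3, C2 and C3 = ring CH2, C4 = isopropyl carbinol, C5 = ring-fusion CH, C6 = acyloxy CH, C7 = CH2, C8 = spiro-epoxide carbon (C14 = its CH2), C9 and C10 = diol CH; α = face of the C1 methyl, β = the other face.
- Feature: the oxygenated C6 lies between C5 and C7 like the central carbon of an oxyallyl unit, and C8–C9–C10–C1 is a latent 1-oxygenated diene (the 9,10-diol is a former alkene, C8 carries oxygen). Cutting C1–C5 and C7–C8 opens the cyclopentane (C1–C5) and the cycloheptane (C1, C5–C10) together and leads to the acyclic chloromethyl ketone 19; its (4+3) cycloaddition closes the five-membered and then the seven-membered ring in one step to give 21.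
- 19 is built from (S)-terpinen-4-ol (1), whose ozonolysis delivers C4 with both arms. The methyl ketone arm becomes an alkyne, syn-carboalumination fixes the (E) C1=C10 bond, Heck and copper C–O couplings append C9=C8–O with retention, and the chloromethyl ketone is unveiled last from a Weinreb amide. The diene oxygen carries a benzyl group because this coupling sequence defines the (1E,3E) geometry, which enolisation of an aldehyde would not guarantee.
- After the cycloaddition: C4–OH-directed reduction of C6, isovalerylation, dihydroxylation of C9=C10 anti to the C1 methyl, C8–OBn to ketone to exocyclic methylene, and C9–OH-directed epoxidation (the oxirane is the last ring formed).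

Key step: step 12

Remark: (S)-(+)-terpinen-4-ol is taken as the commercial single enantiomer of high optical purity; a lot of lower purity would first be enriched (for example by crystallisation of a derivative).

**Route**

Step 1
Reactants: 1 (S)-terpinen-4-ol
Product: 2 triethylsilyl ether of terpinen-4-ol
Conditions: Et3SiOTf, 2,6-lutidine, CH2Cl2, 0 °C
Reagents that add atoms: triethylsilyl trifluoromethanesulfonate, CC[Si](CC)(CC)OS(=O)(=O)C(F)(F)F
Why: Silyl ether formation with a silyl triflate and a hindered pyridine base protects the tertiary alcohol that becomes C4–O without touching the alkene, and the C4 stereocentre comes unchanged from the chiral pool.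

Step 2
Reactants: 2 triethylsilyl ether of terpinen-4-ol
Product: 5 hydroxy ketone, via ozonide 3 (not isolated), via keto aldehyde 4 (not isolated)
Conditions: O3, CH2Cl2, −78 °C; PPh3, −78 °C to rt; then NaBH(OAc)3, AcOH, rt
Reagents that add atoms: ozone, [O-][O+]=O
Why: Ozonolysis with reductive work-up cleaves the ring alkene into the methyl ketone (future C1 and C10) and the aldehyde (future C6), and the chemoselective borohydride NaBH(OAc)3 then reduces only the aldehyde, so the two arms on C4 are differentiated.

Step 3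
Reactants: 5 hydroxy ketone
Product: 6 keto pivalate
Conditions: t-BuCOCl, pyridine, DMAP (cat.), CH2Cl2, 0 °C to rt
Reagents that add atoms: pivaloyl chloride, CC(C)(C)C(=O)Cl
Why: Acylation gives an ester without α-hydrogens that should survive the amide base and the alane of the next two steps and is later cleaved reductively.

Step 4
Reactants: 6 keto pivalate
Product: 8 terminal alkyne, via enol phosphate 7 (not isolated)
Conditions: LiN(iPr)2 (1.1 equiv), THF, −78 °C; ClP(O)(OEt)2, −78 °C to rt; then LiN(iPr)2 (2.3 equiv), −78 °C to rt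
Reagents that add atoms: none
Why: Kinetic deprotonation of the methyl group, O-phosphorylation and base-induced elimination of diethyl phosphate (Negishi methyl ketone to alkyne protocol) turn the acetyl group into the terminal alkyne C1≡C10.

Step 5
Reactants: 8 terminal alkyne
Product: 10 (E)-vinyl iodide pivalate, via alkenylalane 9 (not isolated)
Conditions: Me3Al, Cp2ZrCl2 (0.25 equiv), CH2Cl2, 0 °C to rt; then I2, THF, −30 °C to 0 °C
Reagents that add atoms: trimethylaluminium, C[Al](C)C; iodine, II
Why: Negishi zirconium-catalysed carboalumination adds CH3 and Al syn across the alkyne with Al on the terminal carbon, and iodinolysis with retention gives the (E)-trisubstituted iodide, which installs the future angular methyl and fixes the C1=C10 geometry with the tether trans to C9.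

Step 6
Reactants: 10 (E)-vinyl iodide pivalate
Product: 11 primary alcohol
Conditions: iBu2AlH, CH2Cl2, −78 °C
Reagents that add atoms: none
Why: Reductive ester cleavage with iBu2AlH frees the primary alcohol at low temperature without touching the vinyl iodide or the tertiary silyl ether.

Step 7
Reactants: 11 primary alcohol
Product: 13 carboxylic acid, via aldehyde 12 (not isolated)
Conditions: TEMPO (cat.), PhI(OAc)2, MeCN/H2O, rt
Reagents that add atoms: water, O
Why: Nitroxyl-catalysed oxidation with PhI(OAc)2 in aqueous acetonitrile carries the alcohol through aldehyde 12 and its hydrate to the acid under near-neutral conditions that the vinyl iodide and the silyl ether tolerate.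

Step 8
Reactants: 13 carboxylic acid
Product: 14 Weinreb amide
Conditions: MeNHOMe·HCl, EDC·HCl, HOBt, iPr2NEt, CH2Cl2, 0 °C to rt
Reagents that add atoms: N,O-dimethylhydroxylamine hydrochloride, CNOC.Cl
Why: Carbodiimide amide coupling gives the Weinreb amide, which should pass the palladium and copper steps untouched and later accept exactly one carbanion.

Step 9
Reactants: 14 Weinreb amide; 15 vinylboronic acid pinacol ester
Product: 16 (1E,3E)-dienylboronate
Conditions: Pd(OAc)2 (5 mol%), P(o-tol)3, AgOAc, MeCN, 50 °C
Reagents that add atoms: none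
Why: Heck–Mizoroki coupling of the vinyl iodide with the vinylboronate under anhydrous silver-mediated conditions, which disfavour boron-to-palladium transfer, gives the dienylboronate; syn insertion and syn β-hydride elimination make the new C8=C9 bond (E) and the C1=C10 geometry is retained.

Step 10
Reactants: 16 (1E,3E)-dienylboronate
Product: 17 (1E,3E)-benzyloxydiene Weinreb amide
Conditions: Cu(OAc)2 (2 equiv), Et3N, BnOH (excess), CH2Cl2, 4 Å MS, rt
Reagents that add atoms: benzyl alcohol, OCc1ccccc1
Why: Chan–Lam-type oxidative copper coupling of an alkenylboronate with an alcohol forms the C8–O bond with retention of alkene geometry, so the (1E,3E)-1-benzyloxydiene should be obtained as a single isomer.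

Step 11
Reactants: 17 (1E,3E)-benzyloxydiene Weinreb amide
Product: 19 chloromethyl ketone, via lithium hemiaminal alkoxide 18 (not isolated)
Conditions: ICH2Cl, MeLi·LiBr, THF, −78 °C; sat. NH4Cl, −78 °C
Reagents that add atoms: chloroiodomethane, ClCI
Why: LiCH2Cl, made in situ by iodine–lithium exchange, adds once to the Weinreb amide because the chelated tetrahedral adduct 18 survives until the cold quench (Weinreb ketone synthesis), so the α-chloroketone appears only in the last step before the cycloaddition and the enol ether and silyl ether are untouched.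

Step 12
Reactants: 19 chloromethyl ketone
Product: 21 trans-fused benzyloxy hydroazulenone, via oxyallyl cation 20 (not isolated)
Conditions: Et3N (3 equiv), LiClO4 (3 M), Et2O, rt
Reagents that add atoms: none
Why: Triethylamine enolises the ketone toward C5 and LiClO4 assists loss of chloride from C7, giving the 2-oxidoallyl cation 20 (C5–C6–C7), which the tethered diene traps; the closest known reaction type is the intramolecular (4+3) cycloaddition of oxyallyl cations, generated from α-chloroketones with amine and LiClO4, with tethered dienes. The five-membered ring closes 5-exo by attack of C1, the nucleophilic far terminus of the 1-benzyloxydiene, on the cation terminus C5 (bond C1–C5), and the seven-membered ring closes when the enolate carbon C7 adds to the benzyloxy-stabilised allyl cation at C8 (bond C7–C8), in one asynchronous transition state or in two fast steps. C1 is controlled by the C4 stereocentre: the tether folds with the isopropyl group pseudo-equatorial and the smaller O–SiEt3 group on the face of the developing axial methyl, so the C1 methyl should end up cis to the C4 oxygen. C5 follows from the (E) C1=C10 geometry (tether outside), which admits the trans-fused transition state, and, being α to the new ketone, it can be equilibrated by the amine to the trans-fused isomer with C6 anti to isopropyl; C8 results from suprafacial addition to the (1E,3E)-diene (OBn cis to C2) and is erased in step 19. The step needs the diene to react in its s-cis form at C1 and to close the second bond instead of stopping after the first: the (1E,3E) geometry leaves only H and CH3 inside, the benzyloxy donor makes C1 the nucleophilic and C8 the cationic terminus, and the non-acidic amine/perchlorate medium spares the enol ether and the silyl ether.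

Step 13
Reactants: 21 trans-fused benzyloxy hydroazulenone
Product: 22 β-hydroxy ketone
Conditions: HF·pyridine, pyridine, THF, 0 °C to rt
Reagents that add atoms: none
Why: Fluoride-mediated desilylation with buffered HF·pyridine frees the tertiary C4 alcohol under mildly acidic conditions that avoid retro-aldol opening of the β-hydroxy ketone.

Step 14
Reactants: 22 β-hydroxy ketone
Product: 23 4α,6β-diol
Conditions: Me4NBH(OAc)3, MeCN/AcOH, −30 °C
Reagents that add atoms: none
Why: Hydroxyl-directed reduction (Evans–Saksena): the acetoxyborohydride bound to the α-oriented C4 oxygen delivers hydride intramolecularly to the α face of the C6 ketone, giving the 4,6-anti diol with the new C6 hydroxyl β.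

Step 15
Reactants: 23 4α,6β-diol; 24 isovaleryl chloride
Product: 25 C6 isovalerate
Conditions: pyridine, DMAP (cat.), CH2Cl2, 0 °C to rt
Reagents that add atoms: none
Why: DMAP-catalysed acylation esterifies the secondary C6 hydroxyl, while the tertiary C4 hydroxyl is too hindered to react.

Step 16
Reactants: 25 C6 isovalerate
Product: 26 9β,10β-diol
Conditions: OsO4 (cat.), N-methylmorpholine N-oxide, acetone/H2O, rt
Reagents that add atoms: osmium tetroxide, O=[Os](=O)(=O)=O; N-methylmorpholine N-oxide, C[N+]1([O-])CCOCC1
Why: Catalytic OsO4 syn-dihydroxylation should add both oxygens to the β face of C9=C10, anti to the axial α-methyl on C1 of the trans-fused system (the C8 ether is pseudo-equatorial and does not block that face), which sets C9 and C10.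

Step 17
Reactants: 26 9β,10β-diol
Product: 27 9,10-acetonide
Conditions: 2,2-dimethoxypropane, PPTS (cat.), CH2Cl2, rt
Reagents that add atoms: 2,2-dimethoxypropane, COC(C)(C)OC
Why: Acid-catalysed transketalisation closes the cis-9,10-diol to a five-membered acetonide and leaves the tertiary alcohol free.

Step 18
Reactants: 27 9,10-acetonide
Product: 28 C8 alcohol
Conditions: H2 (1 atm), Pd(OH)2/C, EtOAc, rt
Reagents that add atoms: none
Why: Hydrogenolysis cleaves the benzyl ether, which is possible only now that no alkene remains.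

Step 19
Reactants: 28 C8 alcohol
Product: 29 C8 ketone
Conditions: Dess–Martin periodinane, NaHCO3, CH2Cl2, rt
Reagents that add atoms: none
Why: Dess–Martin oxidation converts the only secondary alcohol into the C8 ketone under non-basic conditions, so the β-acyloxy group at C6 is not eliminated and the acetonide-locked C9 centre is not epimerised.

Step 20
Reactants: 29 C8 ketone
Product: 30 C8 exocyclic alkene
Conditions: Zn, CH2Br2, TiCl4, THF/CH2Cl2, 0 °C to rt
Reagents that add atoms: dibromomethane, BrCBr
Why: Takai–Lombardo methylenation is non-basic and ignores esters, so the enolisable β-acyloxy ketone should give the C8=C14 alkene without elimination.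

Step 21
Reactants: 30 C8 exocyclic alkene
Product: 31 allylic 9β,10β-diol
Conditions: AcOH/H2O (4:1), 40 °C
Reagents that add atoms: none
Why: Mild aqueous acid hydrolysis removes the acetonide and frees the allylic C9 hydroxyl as directing group before the acid-sensitive oxirane is made.

Step 22
Reactants: 31 allylic 9β,10β-diol
Product: 32 CNP0307265.1
Conditions: VO(acac)2 (cat.), t-BuOOH, CH2Cl2, 0 °C
Reagents that add atoms: tert-butyl hydroperoxide, CC(C)(C)OO
Why: Vanadium-catalysed hydroxyl-directed epoxidation (Sharpless type) delivers oxygen to the C8=C14 alkene from the face of the coordinating β-C9 hydroxyl, so the oxirane oxygen is β and the C8 spiro centre is set.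

**Compound list**

1 | (S)-terpinen-4-ol, (1S)-4-methyl-1-(propan-2-yl)cyclohex-3-en-1-ol | CC1=CC[C@](O)(C(C)C)CC1 | starting material
2 | triethyl{[(1S)-4-methyl-1-(propan-2-yl)cyclohex-3-en-1-yl]oxy}silane | CC1=CC[C@](O[Si](CC)(CC)CC)(C(C)C)CC1 | intermediate
3 | secondary ozonide (1,2,4-trioxolane) of 2, silyloxy carbon unchanged, new acetal carbons as formed | CC12CC[C@@](O[Si](CC)(CC)CC)(C(C)C)CC(OO1)O2 | intermediate
4 | (3S)-6-oxo-3-(propan-2-yl)-3-[(triethylsilyl)oxy]heptanal | O=CC[C@](O[Si](CC)(CC)CC)(C(C)C)CCC(C)=O | intermediate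
5 | (5S)-7-hydroxy-5-(propan-2-yl)-5-[(triethylsilyl)oxy]heptan-2-one | OCC[C@](O[Si](CC)(CC)CC)(C(C)C)CCC(C)=O | intermediate
6 | (3S)-6-oxo-3-(propan-2-yl)-3-[(triethylsilyl)oxy]heptyl 2,2-dimethylpropanoate | CC(C)(C)C(=O)OCC[C@](O[Si](CC)(CC)CC)(C(C)C)CCC(C)=O | intermediate
7 | (3S)-6-[(diethoxyphosphoryl)oxy]-3-(propan-2-yl)-3-[(triethylsilyl)oxy]hept-6-en-1-yl 2,2-dimethylpropanoate | CC(C)(C)C(=O)OCC[C@](O[Si](CC)(CC)CC)(C(C)C)CCC(=C)OP(=O)(OCC)OCC | intermediate
8 | (3S)-3-(propan-2-yl)-3-[(triethylsilyl)oxy]hept-6-yn-1-yl 2,2-dimethylpropanoate | CC(C)(C)C(=O)OCC[C@](O[Si](CC)(CC)CC)(C(C)C)CCC#C | intermediate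
9 | (E)-alkenyl(dimethyl)alane from syn-methylalumination of 8 | CC(C)(C)C(=O)OCC[C@](O[Si](CC)(CC)CC)(C(C)C)CC/C(C)=C/[Al](C)C | intermediate
10 | (3S,6E)-7-iodo-6-methyl-3-(propan-2-yl)-3-[(triethylsilyl)oxy]hept-6-en-1-yl 2,2-dimethylpropanoate | CC(C)(C)C(=O)OCC[C@](O[Si](CC)(CC)CC)(C(C)C)CC/C(C)=C/I | intermediate
11 | (3S,6E)-7-iodo-6-methyl-3-(propan-2-yl)-3-[(triethylsilyl)oxy]hept-6-en-1-ol | OCC[C@](O[Si](CC)(CC)CC)(C(C)C)CC/C(C)=C/I | intermediate
12 | (3S,6E)-7-iodo-6-methyl-3-(propan-2-yl)-3-[(triethylsilyl)oxy]hept-6-enal | O=CC[C@](O[Si](CC)(CC)CC)(C(C)C)CC/C(C)=C/I | intermediate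
13 | (3S,6E)-7-iodo-6-methyl-3-(propan-2-yl)-3-[(triethylsilyl)oxy]hept-6-enoic acid | OC(=O)C[C@](O[Si](CC)(CC)CC)(C(C)C)CC/C(C)=C/I | intermediate
14 | (3S,6E)-7-iodo-N-methoxy-N,6-dimethyl-3-(propan-2-yl)-3-[(triethylsilyl)oxy]hept-6-enamide | CON(C)C(=O)C[C@](O[Si](CC)(CC)CC)(C(C)C)CC/C(C)=C/I | intermediate
15 | vinylboronic acid pinacol ester, 4,4,5,5-tetramethyl-2-vinyl-1,3,2-dioxaborolane | C=CB1OC(C)(C)C(C)(C)O1 | starting material
16 | (3S,6E,8E)-N-methoxy-N,6-dimethyl-3-(propan-2-yl)-9-(4,4,5,5-tetramethyl-1,3,2-dioxaborolan-2-yl)-3-[(triethylsilyl)oxy]nona-6,8-dienamide | CON(C)C(=O)C[C@](O[Si](CC)(CC)CC)(C(C)C)CC/C(C)=C/C=C/B1OC(C)(C)C(C)(C)O1 | intermediate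
17 | (3S,6E,8E)-9-(benzyloxy)-N-methoxy-N,6-dimethyl-3-(propan-2-yl)-3-[(triethylsilyl)oxy]nona-6,8-dienamide | CON(C)C(=O)C[C@](O[Si](CC)(CC)CC)(C(C)C)CC/C(C)=C/C=C/OCc1ccccc1 | intermediate
18 | lithium alkoxide of the N-methoxy-N-methyl hemiaminal formed from 17 and LiCH2Cl (new carbinol carbon unspecified) | [Li]OC(CCl)(N(C)OC)C[C@](O[Si](CC)(CC)CC)(C(C)C)CC/C(C)=C/C=C/OCc1ccccc1 | intermediate
19 | (4S,7E,9E)-10-(benzyloxy)-1-chloro-7-methyl-4-(propan-2-yl)-4-[(triethylsilyl)oxy]deca-7,9-dien-2-one (key-step precursor) | ClCC(=O)C[C@](O[Si](CC)(CC)CC)(C(C)C)CC/C(C)=C/C=C/OCc1ccccc1 | intermediate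
20 | 2-oxidoallyl cation (C5–C6–C7) derived from 19 | [CH2+]C([O-])=C[C@](O[Si](CC)(CC)CC)(C(C)C)CC/C(C)=C/C=C/OCc1ccccc1 | intermediate
21 | trans-fused hydroazulen-6-one: C1 CH3 α, C5 H β, C4 OSiEt3 α and isopropyl β, C8 OBn β (expected; either C8 epimer serves), C9=C10 alkene | O=C1C[C@@H](OCc3ccccc3)C=C[C@@]2(C)CC[C@@](O[Si](CC)(CC)CC)(C(C)C)[C@H]12 | intermediate
22 | as 21 with free C4 α-hydroxyl | O=C1C[C@@H](OCc3ccccc3)C=C[C@@]2(C)CC[C@@](O)(C(C)C)[C@H]12 | intermediate
23 | 4α,6β-diol (C6 ketone of 22 reduced, C6 OH β) | O[C@H]1C[C@@H](OCc3ccccc3)C=C[C@@]2(C)CC[C@@](O)(C(C)C)[C@H]12 | intermediate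
24 | isovaleryl chloride, 3-methylbutanoyl chloride | CC(C)CC(=O)Cl | starting material
25 | C6 β-(3-methylbutanoate) of 23 | CC(C)CC(=O)O[C@H]1C[C@@H](OCc3ccccc3)C=C[C@@]2(C)CC[C@@](O)(C(C)C)[C@H]12 | intermediate
26 | 9β,10β-diol of 25 | CC(C)CC(=O)O[C@H]1C[C@@H](OCc3ccccc3)[C@@H](O)[C@@H](O)[C@@]2(C)CC[C@@](O)(C(C)C)[C@H]12 | intermediate
27 | 9,10-O-isopropylidene derivative of 26 | CC(C)CC(=O)O[C@H]1C[C@@H](OCc3ccccc3)[C@H]4OC(C)(C)O[C@H]4[C@@]2(C)CC[C@@](O)(C(C)C)[C@H]12 | intermediate
28 | C8 β-alcohol (debenzylated 27) | CC(C)CC(=O)O[C@H]1C[C@@H](O)[C@H]4OC(C)(C)O[C@H]4[C@@]2(C)CC[C@@](O)(C(C)C)[C@H]12 | intermediate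
29 | C8 ketone | CC(C)CC(=O)O[C@H]1CC(=O)[C@H]4OC(C)(C)O[C@H]4[C@@]2(C)CC[C@@](O)(C(C)C)[C@H]12 | intermediate
30 | C8 exocyclic methylene (C8=C14) acetonide | CC(C)CC(=O)O[C@H]1CC(=C)[C@H]4OC(C)(C)O[C@H]4[C@@]2(C)CC[C@@](O)(C(C)C)[C@H]12 | intermediate
31 | C8 exocyclic methylene 9β,10β-diol | CC(C)CC(=O)O[C@H]1CC(=C)[C@@H](O)[C@@H](O)[C@@]2(C)CC[C@@](O)(C(C)C)[C@H]12 | intermediate
32 | CNP0307265.1: 8,14-epoxide (oxygen β), 9β,10β-diol, 4α-hydroxy-4β-isopropyl, 1α-methyl, 5β-H, 6β-(3-methylbutanoyloxy) trans-hydroazulene | CC(C)CC(=O)O[C@H]1C[C@]2(CO2)[C@@H](O)[C@@H](O)[C@@]2(C)CC[C@@](O)(C(C)C)[C@H]12 | target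

**Step count**

Total steps: 22. Longest linear sequence: 22 steps (from 1).

**Steps most likely to fail**

1. Step 12. After the first C–C bond (C1–C5) the benzyloxy-stabilised cation may lose a proton or the benzyl group instead of closing the seven-membered ring, or the enol ether may not survive the ionising medium. The fallback introduces the C8 oxygen after the cycloaddition instead of before it. It sets out from 14: Suzuki–Miyaura coupling with 15 (Pd(PPh3)4, K3PO4, THF/H2O) should give the terminal (E)-diene amide F1. LiCH2Cl as in step 11 gives the chloromethyl ketone F2. Et3N/LiClO4 then runs the (4+3) cycloaddition on an all-carbon diene, the best-precedented partner, to give the C8-unsubstituted trans-hydroazulenone F3. Allylic hydroxylation with SeO2 (cat.)/t-BuOOH, for which only C8 carries allylic hydrogens, gives the allylic alcohol F4. Benzylation with 2-benzyloxy-1-methylpyridinium triflate/MgO comes back to the route at 21 (either C8 epimer; the centre is erased at 29).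

2. Step 10. Protodeboronation or oxidative homocoupling of the dienylboronate may outrun C–O bond formation with the alcohol. The fallback is an Ullmann-type coupling of a dienyl iodide instead of an oxidative coupling of the boronate. It sets out from 14: Stille coupling with excess (E)-1,2-bis(tributylstannyl)ethene (Pd(PPh3)4, DMF) should give the dienylstannane F5. Iododestannylation (I2, CH2Cl2, 0 °C) gives the (1E,3E)-dienyl iodide F6 with retention. CuI/3,4,7,8-tetramethyl-1,10-phenanthroline/Cs2CO3 with benzyl alcohol in toluene at 80 °C comes back at 17.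

3. Step 9. Transfer of the vinyl group from boron (Suzuki-type coupling) or loss of insertion regiocontrol may compete with the Heck pathway. The fallback uses alkyne coupling and hydroboration in place of the Heck reaction. It sets out from 14: Sonogashira coupling with ethynyltrimethylsilane (Pd(PPh3)4, CuI, Et3N) should give the silyl enyne F7. K2CO3/MeOH gives the terminal enyne F8. Cp2ZrHCl-catalysed syn-hydroboration with pinacolborane comes back at 16.

**Further compounds**

F1 | step 12 | (3S,6E)-N-methoxy-N,6-dimethyl-3-(propan-2-yl)-3-[(triethylsilyl)oxy]nona-6,8-dienamide | CON(C)C(=O)C[C@](O[Si](CC)(CC)CC)(C(C)C)CC/C(C)=C/C=C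
F2 | step 12 | (4S,7E)-1-chloro-7-methyl-4-(propan-2-yl)-4-[(triethylsilyl)oxy]deca-7,9-dien-2-one | ClCC(=O)C[C@](O[Si](CC)(CC)CC)(C(C)C)CC/C(C)=C/C=C
F3 | step 12 | trans-fused hydroazulen-6-one as 21 but with CH2 at C8 | O=C1CCC=C[C@@]2(C)CC[C@@](O[Si](CC)(CC)CC)(C(C)C)[C@H]12
F4 | step 12 | C8 allylic alcohol of F3 (C8 configuration not fixed) | O=C1CC(O)C=C[C@@]2(C)CC[C@@](O[Si](CC)(CC)CC)(C(C)C)[C@H]12
F5 | step 10 | (3S,6E,8E)-N-methoxy-N,6-dimethyl-3-(propan-2-yl)-9-(tributylstannyl)-3-[(triethylsilyl)oxy]nona-6,8-dienamide | CON(C)C(=O)C[C@](O[Si](CC)(CC)CC)(C(C)C)CC/C(C)=C/C=C/[Sn](CCCC)(CCCC)CCCC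
F6 | step 10 | (3S,6E,8E)-9-iodo-N-methoxy-N,6-dimethyl-3-(propan-2-yl)-3-[(triethylsilyl)oxy]nona-6,8-dienamide | CON(C)C(=O)C[C@](O[Si](CC)(CC)CC)(C(C)C)CC/C(C)=C/C=C/I
F7 | step 9 | (3S,6E)-N-methoxy-N,6-dimethyl-3-(propan-2-yl)-3-[(triethylsilyl)oxy]-9-(trimethylsilyl)non-6-en-8-ynamide | CON(C)C(=O)C[C@](O[Si](CC)(CC)CC)(C(C)C)CC/C(C)=C/C#C[Si](C)(C)C
F8 | step 9 | (3S,6E)-N-methoxy-N,6-dimethyl-3-(propan-2-yl)-3-[(triethylsilyl)oxy]non-6-en-8-ynamide | CON(C)C(=O)C[C@](O[Si](CC)(CC)CC)(C(C)C)CC/C(C)=C/C#C
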